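Early in this run, the west flask, the one you are asked about, moves fast: a single-handed free catalyst carries the racemic substrates to 20.4% of left-handed product by 1.33 h. It then stalls, standing at 35.9% at 5.00 h and 38.5% at 20.0 h.

- west: left-handed substrate 0.25 M; right-handed substrate 0.25 M; reagent 0.375 M; free catalyst 0.20 mM; the very flask that is asked about, followed so far
- flask: left-handed substrate 0.25 M; reagent 0.375 M; free catalyst 0.20 mM; right-handed substrate 0.25 M; time 30 h

west run (percent of the left-handed substrate and right-handed substrate together charged): time / h: left-handed product / % = 1.33: 20.4; 2.50: 29.4; 5.00: 35.9; 10.0: 36.3; 20.0: 38.5

(each reading ± 1 percentage point)

- Tuesday's: at 30 h take out 90% of the left-handed product then present, then wait 10 h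
- Sunday's: at 30 h add free catalyst, 100% of the amount charged, then wait 10 h
- Saturday's: at 30 h add reagent, 100% of the amount charged, then wait 10 h
- Thursday's: change nothing and wait 10 h more

- free catalyst is single-handed; left-handed substrate and right-handed substrate are mirror images of each other, charged as a racemate, each of them at the stated concentration
- removed left-handed product is counted in
- additions bring no volume worth counting

* left-handed product, in percent of the left-handed substrate and right-handed substrate together first charged, at 30 h
* the option that brings most further left-handed product ("none" if no option brings more than 2 percentage points) (Tuesday's / Sunday's / Saturday's / Thursday's / none)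
* left-handed product present, with what was taken out counted in, in percent of the left-handed substrate and right-handed substrate together first charged, after Sunday's
* left-handed product present, with what was taken out counted in, in percent of the left-handed substrate and right-handed substrate together first charged, after Saturday's

Ask first what end state the charge allows. Suppose each product molecule of either hand costs one reagent, and call the reagent charge over both substrates together the budget, 75.0%. That is less than the 100% the substrates could take, which would make reagent the limiting reagent. The last reading over the budget gives 0.513: this is the left-hand share, the part of the reagent that ends in left-handed product, as read with the scatter of one reading.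

A share of half is what two mirror-image substrates dividing the reagent would give, so you read the stall as the budget's end. Your reckoning is then about 38.5% now, and waiting, removal or catalyst gain nothing. Saturday's raises the budget to 150%, which carries left-handed product to its ceiling of 50.0%.

The forecast gives 38% now, Saturday's as best, 38.5% after Sunday's and 48.5% after Saturday's, a little below your ceiling, saying “Fresh reagent should drive the left-handed substrate almost to completion”.

The flask gives 38.1% with 0% of the reagent left at 30.0 h. Saturday's is best, gaining 12 percentage points; Sunday's stays at 38.1% and Saturday's reaches 50.0%.

    free catalyst + left-handed substrate ⇌ catalyst intermediate A (K = 4.11 L mol⁻¹, k = 14.4 L mol⁻¹ s⁻¹)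
    free catalyst + right-handed substrate ⇌ catalyst intermediate B (K = 9.85 L mol⁻¹, k = 11.4 L mol⁻¹ s⁻¹)
    reagent + catalyst intermediate B → free catalyst + right-handed product (k = 1.22 L mol⁻¹ s⁻¹)
    2 free catalyst ⇌ resting dimer, settled at all times (K = 1830 L mol⁻¹)
    reagent ⇌ dormant form (K = 0.310, k = 4.94 × 10⁻⁴ s⁻¹)
    reagent + catalyst intermediate A → free catalyst + left-handed product (k = 3.08 L mol⁻¹ s⁻¹)

Part of the reason the flask stops at 38.1% is the reagent taken by catalyst intermediate B to make right-handed product: the run without that step reaches 50.0%. A large single effect on Saturday's gain is the turning of free catalyst and right-handed substrate into catalyst intermediate B: with that turning taken away, both ways, the gain falls from 12 points to 0 points. Held against Saturday's, 0.513 of the new budget is 77.0%, more than the 50.0% reached, so the ceiling stands in place of the budget. A neighbour flask with 0.15 M of reagent has a budget of 30.0%, and the share makes that 15.4%; that flask gives 15.4%.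

The runs were computed for substances that don't exist; scatter was added.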